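**Plan**
- Retrosynthetic cuts, in order: the two benzyl ester C–O bonds and the malate acyl–O bond at the chain oxygen; then the oxolanone C4–C5 bond together with C5–O1, which removes the lactone carbonyl as CO and leaves a vinyl group and a free hydroxyl on C2; then the C2–C1′ bond between the carbinol carbon and the chain-bearing CH (aldol).
- Forward: the chain thioester is made into its silylketene thioacetal and added to a keto ester that carries a 2-(methylsulfanyl)ethyl arm; the thioether is turned into the vinyl group; the only ring is closed by carbonylation; desilylation, malate half-ester formation and hydrogenolysis finish the route.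
- Enabling feature: in the 5-oxooxolane ring the carbonyl C5 is bonded only to O1 and to the unsubstituted C4H2–C3H2 unit, and O1 sits on the fully substituted C2. C3–C4 can therefore be a vinyl group on C2, C5 can come from CO, and the C2 hydroxyl, four atoms from the vinyl terminus, closes the five-membered ring (formal (4+1) carbonylative annulation).
- Stereochemistry: C2 and C1′ are set together in one catalyst-controlled syn Mukaiyama aldol addition (Cu(OTf)2 with the (R,R)-t-Bu-box ligand) and are not touched afterwards; the malate centre comes from (R)-malic acid.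

Key step: step 8

Assumption: compounds 1, 6 and 15, the (R,R)-t-Bu-box ligand and all reagents are taken as commercial; sulfoxide 11 forms as both sulfur epimers, which converge on 12.

**Route**

Step 1
Reactants: 1 12-hydroxydodecanoic acid
Product: 3 12-[(tert-butyldiphenylsilyl)oxy]dodecanoic acid, via bis-silylated ester 2 (not isolated)
Conditions: TBDPSCl (2.2 equiv), imidazole, DMF, rt; then AcOH–THF–H2O, rt
Reagents that add atoms: tert-butyl(chloro)diphenylsilane CC(C)(C)[Si](Cl)(c1ccccc1)c1ccccc1
Why: Silylation caps both the hydroxyl and the acid, and the far more labile silyl ester is then hydrolysed selectively by aqueous acetic acid while the primary silyl ether survives (silyl ether protection).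

Step 2
Reactants: 3 12-[(tert-butyldiphenylsilyl)oxy]dodecanoic acid
Product: 4 S-tert-butyl 12-[(tert-butyldiphenylsilyl)oxy]dodecanethioate
Conditions: t-BuSH, DCC, DMAP (cat.), CH2Cl2, 0 °C to rt
Reagents that add atoms: 2-methylpropane-2-thiol CC(C)(C)S
Why: Carbodiimide coupling (Steglich esterification applied to a thiol) gives the tert-butyl thioester, the donor class that serves best in the catalytic aldol addition of step 5.

Step 3
Reactants: 4 S-tert-butyl 12-[(tert-butyldiphenylsilyl)oxy]dodecanethioate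
Product: 5 tert-butyl{[(11Z)-12-(tert-butylsulfanyl)-12-[(trimethylsilyl)oxy]dodec-11-en-1-yl]oxy}diphenylsilane
Conditions: LDA, THF, −78 °C; then TMSCl, −78 °C to rt
Reagents that add atoms: chlorotrimethylsilane C[Si](C)(C)Cl
Why: Kinetic enolisation of the thioester in THF and O-silylation should give mainly the (Z)-silylketene thioacetal, and the following addition is expected to give the syn adduct from either enolsilane geometry.

Step 4
Reactants: 6 sodium 4-(methylsulfanyl)-2-oxobutanoate
Product: 7 benzyl 4-(methylsulfanyl)-2-oxobutanoate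
Conditions: BnBr, DMF, rt
Reagents that add atoms: benzyl bromide BrCc1ccccc1
Why: SN2 O-alkylation of the carboxylate gives the benzyl α-keto ester, whose thioether arm is a latent vinyl group.

Step 5
Reactants: 5 tert-butyl{[(11Z)-12-(tert-butylsulfanyl)-12-[(trimethylsilyl)oxy]dodec-11-en-1-yl]oxy}diphenylsilane, 7 benzyl 4-(methylsulfanyl)-2-oxobutanoate
Product: 9 benzyl (2R,3R)-3-[(tert-butylsulfanyl)carbonyl]-13-[(tert-butyldiphenylsilyl)oxy]-2-hydroxy-2-[2-(methylsulfanyl)ethyl]tridecanoate, via trimethylsilyl ether 8 (not isolated)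
Conditions: Cu(OTf)2 (10 mol%), (R,R)-t-Bu-box (11 mol%), THF, −78 °C; then 1 M HCl, THF, rt
Reagents that add atoms: none
Why: This is an enantioselective Mukaiyama aldol addition to an α-keto ester held as a five-membered chelate on divalent copper; by analogy with pyruvate esters the (R,R)-ligand should leave the re face of the ketone open to give the (2R) carbinol, the open transition state should place the chain syn to the hydroxyl to give the (3R) centre, and dilute acid cleaves silyl ether 8.

Step 6
Reactants: 9 benzyl (2R,3R)-3-[(tert-butylsulfanyl)carbonyl]-13-[(tert-butyldiphenylsilyl)oxy]-2-hydroxy-2-[2-(methylsulfanyl)ethyl]tridecanoate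
Product: 10 dibenzyl (2R,3R)-3-{10-[(tert-butyldiphenylsilyl)oxy]decyl}-2-hydroxy-2-[2-(methylsulfanyl)ethyl]butanedioate
Conditions: AgO2CCF3 (3 equiv), BnOH (5 equiv), CH2Cl2, rt
Reagents that add atoms: benzyl alcohol OCc1ccccc1
Why: Thiophilic activation of the tert-butyl thioester by the silver salt and acyl transfer to benzyl alcohol (thiophile-promoted thioester alcoholysis) gives the second benzyl ester without base, which spares the retro-aldol-prone tertiary aldol; the excess silver allows for binding to the thioether.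

Step 7
Reactants: 10 dibenzyl (2R,3R)-3-{10-[(tert-butyldiphenylsilyl)oxy]decyl}-2-hydroxy-2-[2-(methylsulfanyl)ethyl]butanedioate
Product: 12 dibenzyl (2R,3R)-3-{10-[(tert-butyldiphenylsilyl)oxy]decyl}-2-ethenyl-2-hydroxybutanedioate, via sulfoxide 11 (not isolated)
Conditions: 30% H2O2 (1.05 equiv), (CF3)2CHOH, rt; evaporate; then 1,2-dichlorobenzene, NaHCO3, 150 °C
Reagents that add atoms: none
Why: Chemoselective oxidation of the dialkyl sulfide to the sulfoxide and thermal syn-elimination (sulfoxide pyrolysis, as in the conversion of methionine into vinylglycine) remove methanesulfenic acid, and since only the CH2 next to C2 carries β-hydrogens the terminal vinyl group must result.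

Step 8
Reactants: 12 dibenzyl (2R,3R)-3-{10-[(tert-butyldiphenylsilyl)oxy]decyl}-2-ethenyl-2-hydroxybutanedioate
Product: 13 benzyl (2R)-2-[(1R)-1-[(benzyloxy)carbonyl]-11-[(tert-butyldiphenylsilyl)oxy]undecyl]-5-oxooxolane-2-carboxylate
Conditions: Pd(dba)2 (5 mol%), dppb (5 mol%), CO/H2 (1:1, 40 bar), CH2Cl2, 100 °C
Reagents that add atoms: carbon monoxide [C-]#[O+]
Why: Zerovalent palladium with 1,4-bis(diphenylphosphino)butane under CO/H2 should form a palladium hydride that adds across the vinyl group with the metal on the terminal carbon; CO then inserts to make the CH2–C(=O) bond (ring C4–C5), and the acyl palladium is taken by the tertiary C2 hydroxyl, which releases the lactone and returns the hydride. The closest known reaction type is the palladium-catalysed cyclocarbonylation (intramolecular hydro-alkoxycarbonylation) of tertiary allylic alcohols to γ-butyrolactones. The five-membered oxolanone closes by a 5-exo-trig acyl substitution at the new carbonyl carbon, so CO acts as a one-carbon partner to the four-atom O–C–C=C unit in a formal (4+1) annulation. No stereocentre is created and no bond to C2 or to the neighbouring CH is broken, so both keep the configuration set in step 5. The step needs linear instead of branched insertion, which the fully substituted C2 next to the alkene should enforce, and carbonylation instead of ionisation or isomerisation, which the C2 ester (no stabilised allyl cation) and the absence of a carbinol hydrogen should secure.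

Step 9
Reactants: 13 benzyl (2R)-2-[(1R)-1-[(benzyloxy)carbonyl]-11-[(tert-butyldiphenylsilyl)oxy]undecyl]-5-oxooxolane-2-carboxylate
Product: 14 benzyl (2R)-2-[(1R)-1-[(benzyloxy)carbonyl]-11-hydroxyundecyl]-5-oxooxolane-2-carboxylate
Conditions: HF·pyridine, THF, 0 °C to rt
Reagents that add atoms: none
Why: Fluoride cleaves the Si–O bond of the silyl ether under buffered acidic conditions that leave the lactone and the benzyl esters untouched (silyl ether deprotection).

Step 10
Reactants: 15 (R)-malic acid
Product: 16 (3R)-2,5-dioxooxolan-3-yl trifluoroacetate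
Conditions: (CF3CO)2O, neat, 0 °C to rt; evaporate
Reagents that add atoms: trifluoroacetic anhydride O=C(OC(=O)C(F)(F)F)C(F)(F)F
Why: Trifluoroacetic anhydride dehydrates the diacid to the cyclic anhydride and acylates the hydroxyl without breaking any bond to the stereocentre (mixed-anhydride cyclodehydration).

Step 11
Reactants: 14 benzyl (2R)-2-[(1R)-1-[(benzyloxy)carbonyl]-11-hydroxyundecyl]-5-oxooxolane-2-carboxylate, 16 (3R)-2,5-dioxooxolan-3-yl trifluoroacetate
Product: 18 (3R)-4-{[(11R)-11-[(benzyloxy)carbonyl]-11-[(2R)-2-[(benzyloxy)carbonyl]-5-oxooxolan-2-yl]undecyl]oxy}-3-hydroxy-4-oxobutanoic acid, via trifluoroacetate ester 17 (not isolated)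
Conditions: 16 (2.5 equiv), CH2Cl2, rt; then THF–H2O, rt
Reagents that add atoms: none
Why: Alcoholysis of the unsymmetrical cyclic anhydride should occur at the carbonyl next to the electron-withdrawing trifluoroacetoxy group, which gives the 1-ester with the 4-acid free, and the labile trifluoroacetate is solvolysed in the aqueous work-up (regioselective anhydride opening).

Step 12
Reactants: 18 (3R)-4-{[(11R)-11-[(benzyloxy)carbonyl]-11-[(2R)-2-[(benzyloxy)carbonyl]-5-oxooxolan-2-yl]undecyl]oxy}-3-hydroxy-4-oxobutanoic acid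
Product: 19 (2R)-2-[(1R)-1-carboxy-11-{[(2R)-3-carboxy-2-hydroxypropanoyl]oxy}undecyl]-5-oxooxolane-2-carboxylic acid
Conditions: H2 (1 atm), 10% Pd/C, EtOAc, rt
Reagents that add atoms: none
Why: Hydrogenolysis of the two benzyl esters frees the acids under neutral conditions that touch neither the lactone, the malate ester nor any stereocentre.

**Compound list**

1 | 12-hydroxydodecanoic acid | OCCCCCCCCCCCC(=O)O | starting material
2 | tert-butyldiphenylsilyl 12-[(tert-butyldiphenylsilyl)oxy]dodecanoate | CC(C)(C)[Si](c1ccccc1)(c1ccccc1)OCCCCCCCCCCCC(=O)O[Si](c1ccccc1)(c1ccccc1)C(C)(C)C | intermediate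
3 | 12-[(tert-butyldiphenylsilyl)oxy]dodecanoic acid | CC(C)(C)[Si](c1ccccc1)(c1ccccc1)OCCCCCCCCCCCC(=O)O | intermediate
4 | S-tert-butyl 12-[(tert-butyldiphenylsilyl)oxy]dodecanethioate | CC(C)(C)[Si](c1ccccc1)(c1ccccc1)OCCCCCCCCCCCC(=O)SC(C)(C)C | intermediate
5 | tert-butyl{[(11Z)-12-(tert-butylsulfanyl)-12-[(trimethylsilyl)oxy]dodec-11-en-1-yl]oxy}diphenylsilane | CC(C)(C)[Si](c1ccccc1)(c1ccccc1)OCCCCCCCCCC/C=C(/O[Si](C)(C)C)SC(C)(C)C | intermediate
6 | sodium 4-(methylsulfanyl)-2-oxobutanoate | CSCCC(=O)C(=O)[O-].[Na+] | starting material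
7 | benzyl 4-(methylsulfanyl)-2-oxobutanoate | CSCCC(=O)C(=O)OCc1ccccc1 | intermediate
8 | benzyl (2R,3R)-3-[(tert-butylsulfanyl)carbonyl]-13-[(tert-butyldiphenylsilyl)oxy]-2-[2-(methylsulfanyl)ethyl]-2-[(trimethylsilyl)oxy]tridecanoate | CC(C)(C)[Si](c1ccccc1)(c1ccccc1)OCCCCCCCCCC[C@@H](C(=O)SC(C)(C)C)[C@@](O[Si](C)(C)C)(C(=O)OCc1ccccc1)CCSC | intermediate
9 | benzyl (2R,3R)-3-[(tert-butylsulfanyl)carbonyl]-13-[(tert-butyldiphenylsilyl)oxy]-2-hydroxy-2-[2-(methylsulfanyl)ethyl]tridecanoate | CC(C)(C)[Si](c1ccccc1)(c1ccccc1)OCCCCCCCCCC[C@@H](C(=O)SC(C)(C)C)[C@@](O)(C(=O)OCc1ccccc1)CCSC | intermediate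
10 | dibenzyl (2R,3R)-3-{10-[(tert-butyldiphenylsilyl)oxy]decyl}-2-hydroxy-2-[2-(methylsulfanyl)ethyl]butanedioate | CC(C)(C)[Si](c1ccccc1)(c1ccccc1)OCCCCCCCCCC[C@@H](C(=O)OCc1ccccc1)[C@@](O)(C(=O)OCc1ccccc1)CCSC | intermediate
11 | dibenzyl (2R,3R)-3-{10-[(tert-butyldiphenylsilyl)oxy]decyl}-2-hydroxy-2-[2-(methanesulfinyl)ethyl]butanedioate (both sulfur epimers) | CC(C)(C)[Si](c1ccccc1)(c1ccccc1)OCCCCCCCCCC[C@@H](C(=O)OCc1ccccc1)[C@@](O)(C(=O)OCc1ccccc1)CCS(C)=O | intermediate
12 | dibenzyl (2R,3R)-3-{10-[(tert-butyldiphenylsilyl)oxy]decyl}-2-ethenyl-2-hydroxybutanedioate | CC(C)(C)[Si](c1ccccc1)(c1ccccc1)OCCCCCCCCCC[C@@H](C(=O)OCc1ccccc1)[C@@](O)(C(=O)OCc1ccccc1)C=C | intermediate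
13 | benzyl (2R)-2-[(1R)-1-[(benzyloxy)carbonyl]-11-[(tert-butyldiphenylsilyl)oxy]undecyl]-5-oxooxolane-2-carboxylate | CC(C)(C)[Si](c1ccccc1)(c1ccccc1)OCCCCCCCCCC[C@@H](C(=O)OCc1ccccc1)[C@@]1(C(=O)OCc2ccccc2)CCC(=O)O1 | intermediate
14 | benzyl (2R)-2-[(1R)-1-[(benzyloxy)carbonyl]-11-hydroxyundecyl]-5-oxooxolane-2-carboxylate | OCCCCCCCCCC[C@@H](C(=O)OCc1ccccc1)[C@@]1(C(=O)OCc2ccccc2)CCC(=O)O1 | intermediate
15 | (R)-malic acid, (2R)-2-hydroxybutanedioic acid | O=C(O)C[C@@H](O)C(=O)O | starting material
16 | (3R)-2,5-dioxooxolan-3-yl trifluoroacetate | O=C1C[C@@H](OC(=O)C(F)(F)F)C(=O)O1 | intermediate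
17 | (3R)-4-{[(11R)-11-[(benzyloxy)carbonyl]-11-[(2R)-2-[(benzyloxy)carbonyl]-5-oxooxolan-2-yl]undecyl]oxy}-4-oxo-3-[(trifluoroacetyl)oxy]butanoic acid | O=C(O)C[C@@H](OC(=O)C(F)(F)F)C(=O)OCCCCCCCCCC[C@@H](C(=O)OCc1ccccc1)[C@@]1(C(=O)OCc2ccccc2)CCC(=O)O1 | intermediate
18 | (3R)-4-{[(11R)-11-[(benzyloxy)carbonyl]-11-[(2R)-2-[(benzyloxy)carbonyl]-5-oxooxolan-2-yl]undecyl]oxy}-3-hydroxy-4-oxobutanoic acid | O=C(O)C[C@@H](O)C(=O)OCCCCCCCCCC[C@@H](C(=O)OCc1ccccc1)[C@@]1(C(=O)OCc2ccccc2)CCC(=O)O1 | intermediate
19 | (2R)-2-[(1R)-1-carboxy-11-{[(2R)-3-carboxy-2-hydroxypropanoyl]oxy}undecyl]-5-oxooxolane-2-carboxylic acid | O=C(O)C[C@@H](O)C(=O)OCCCCCCCCCC[C@@H](C(=O)O)[C@@]1(C(=O)O)CCC(=O)O1 | target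

**Count and risks**

Total steps: 12. Longest linear sequence: 10 (steps 1, 2, 3, 5, 6, 7, 8, 9, 11, 12).

Step 8. The palladium hydride may hydrogenate the vinyl group or insert at the internal carbon, and ionisation of the allylic C–O bond would erase the C2 stereocentre. The fallback sets out from 12 and returns at 13. Linear-selective hydroformylation with Rh(CO)2(acac) and Xantphos under CO/H2 (10 bar) in toluene at 70 °C should give the γ-hydroxy aldehyde as its cyclic hemiacetal, benzyl (2R)-2-[(1R)-1-[(benzyloxy)carbonyl]-11-[(tert-butyldiphenylsilyl)oxy]undecyl]-5-hydroxyoxolane-2-carboxylate F1 (both anomers). Oxidation of this lactol with catalytic TEMPO and PhI(OAc)2 in CH2Cl2 then gives 13. No bond to either stereocentre is involved.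

Step 5. Facial discrimination at the ketone may be weaker than with pyruvates, because the thioether can occupy a coordination site on copper, and syn selectivity may drop with the long-chain donor. The fallback sets out from 3 and returns at 10. DCC/DMAP acylation of 4-benzyl-1,3-thiazolidine-2-thione (enantiomer chosen for the 2R,3R configuration of the adduct) with 3 gives 4-benzyl-3-{12-[(tert-butyldiphenylsilyl)oxy]dodecanoyl}-1,3-thiazolidine-2-thione F2. Its chlorotitanium enolate (TiCl4, i-Pr2NEt, N-methylpyrrolidinone, CH2Cl2, −78 °C) is added to keto ester 7 to give benzyl (2R,3R)-3-[(4-benzyl-2-sulfanylidene-1,3-thiazolidin-3-yl)carbonyl]-13-[(tert-butyldiphenylsilyl)oxy]-2-hydroxy-2-[2-(methylsulfanyl)ethyl]tridecanoate F3. The stereoisomers of this adduct are diastereomers and can be separated on silica, so stereochemical purity no longer rests on catalyst enantioselectivity. Displacement of the auxiliary by benzyl alcohol with DMAP in CH2Cl2 gives 10.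

Step 7. At the temperature of the sulfoxide elimination the tertiary aldol may undergo retro-aldol cleavage or dehydration, and methanesulfenic acid may add back to the new alkene. The fallback sets out from 10 and returns at 12. Imidation of the sulfide with chloramine-T in MeOH–CH2Cl2 gives the N-tosylsulfilimine, dibenzyl (2R,3R)-3-{10-[(tert-butyldiphenylsilyl)oxy]decyl}-2-hydroxy-2-{2-[S-methyl-N-(4-methylbenzenesulfonyl)sulfinimidoyl]ethyl}butanedioate F4. This S–N leaving group should undergo syn-elimination in toluene at about 90 °C with loss of a neutral sulfenamide, giving 12.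

**Further compounds**

F1 | step 8 | benzyl (2R)-2-[(1R)-1-[(benzyloxy)carbonyl]-11-[(tert-butyldiphenylsilyl)oxy]undecyl]-5-hydroxyoxolane-2-carboxylate | CC(C)(C)[Si](c1ccccc1)(c1ccccc1)OCCCCCCCCCC[C@@H](C(=O)OCc1ccccc1)[C@@]1(C(=O)OCc2ccccc2)CCC(O)O1
F2 | step 5 | 4-benzyl-3-{12-[(tert-butyldiphenylsilyl)oxy]dodecanoyl}-1,3-thiazolidine-2-thione (one enantiomer; the SMILES of F2 and F3 omit the configuration of the auxiliary) | CC(C)(C)[Si](c1ccccc1)(c1ccccc1)OCCCCCCCCCCCC(=O)N1C(Cc2ccccc2)CSC1=S
F3 | step 5 | benzyl (2R,3R)-3-[(4-benzyl-2-sulfanylidene-1,3-thiazolidin-3-yl)carbonyl]-13-[(tert-butyldiphenylsilyl)oxy]-2-hydroxy-2-[2-(methylsulfanyl)ethyl]tridecanoate | CC(C)(C)[Si](c1ccccc1)(c1ccccc1)OCCCCCCCCCC[C@@H](C(=O)N1C(Cc2ccccc2)CSC1=S)[C@@](O)(C(=O)OCc1ccccc1)CCSC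
F4 | step 7 | dibenzyl (2R,3R)-3-{10-[(tert-butyldiphenylsilyl)oxy]decyl}-2-hydroxy-2-{2-[S-methyl-N-(4-methylbenzenesulfonyl)sulfinimidoyl]ethyl}butanedioate | CC(C)(C)[Si](c1ccccc1)(c1ccccc1)OCCCCCCCCCC[C@@H](C(=O)OCc1ccccc1)[C@@](O)(C(=O)OCc1ccccc1)CCS(C)=NS(=O)(=O)c1ccc(C)cc1
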